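Early times lie partly before our first reading: at 0.48 h Wednesday's run has already turned 17.2% of its starting material into target, so what came before that reading shows only as a sum, and our slow-motion account begins there.

all flasks: free catalyst 0.0240 M
- Wednesday's: starting material 0.800 M; reagent 0.640 M
- Saturday's: starting material 0.400 M; reagent 0.240 M
- Sunday's: starting material 0.800 M; reagent 1.90 M
- Tuesday's: starting material 0.400 M; reagent 0.640 M
- Monday's: starting material 2.40 M; reagent 1.30 M; time 12 h

| run | time / h | [target] / M |
|---|---|---|
| Wednesday's run | 0.48 | 0.138 |
| Wednesday's run | 0.82 | 0.195 |
| Wednesday's run | 1.4 | 0.258 |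
| Wednesday's run | 2.4 | 0.329 |
| Wednesday's run | 4.1 | 0.402 |
| Wednesday's run | 7.0 | 0.481 |
| Wednesday's run | 12 | 0.546 |
| Saturday's run | 0.48 | 0.032 |
| Saturday's run | 0.82 | 0.044 |
| Saturday's run | 1.4 | 0.055 |
| Saturday's run | 2.4 | 0.082 |
| Saturday's run | 4.1 | 0.120 |
| Saturday's run | 7.0 | 0.151 |
| Saturday's run | 12 | 0.177 |
| Sunday's run | 0.48 | 0.377 |
| Sunday's run | 0.82 | 0.461 |
| Sunday's run | 1.4 | 0.557 |
| Sunday's run | 2.4 | 0.656 |
| Sunday's run | 4.1 | 0.723 |
| Sunday's run | 7.0 | 0.782 |
| Sunday's run | 12 | 0.797 |
| Tuesday's run | 0.48 | 0.080 |
| Tuesday's run | 0.82 | 0.110 |
| Tuesday's run | 1.4 | 0.136 |
| Tuesday's run | 2.4 | 0.184 |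
| Tuesday's run | 4.1 | 0.240 |
| Tuesday's run | 7.0 | 0.290 |
| Tuesday's run | 12 | 0.342 |

(readings scatter by 0.004 M)

1. apparent order in [reagent] of the starting rate, round the charge of the Wednesday's run (the rate where two percent of its starting material have turned into target)
2. apparent order in [starting material] of the starting rate, round the charge of the Wednesday's run (the rate where two percent of its starting material have turned into target) (one fixed amount of target, the same in the runs compared)
3. the Saturday's run starts with 0.400 M less of starting material and of reagent than the Wednesday's run, and with no target. Compared where both hold the same amount of starting material, once fifteen percent of what the Saturday's run was charged with has turned into target, is the Saturday's run faster, slower or alike (within a tenth)?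
4. target in the Monday's run at 12 h, as a share of the starting material charged

- Overall: starting material + reagent -> target, with free catalyst as catalyst.
- Constant volume, constant temperature.
- "The second partner" is reagent.
- An order is taken over about fifteen percent of the charge, up and down.

At 12 h Wednesday's run shows 4.82 L mol⁻¹. This is its clock reading, the natural logarithm of the fraction of starting material left over the fraction of reagent left, divided by the charged starting material minus the charged reagent. For a rate first order in each partner, this reading is the rate constant summed over time, whatever the charge.

At its first reading Wednesday's clock already stands at 0.335 L mol⁻¹, at 0.48 h. In the middle it reads 2.96 L mol⁻¹ at 7.0 h, which gives a late pace of 0.372 L mol⁻¹ h⁻¹. The first stretch therefore ran at about twice that pace. At the end, Saturday's run reads 4.71 L mol⁻¹ and Tuesday's 4.86 L mol⁻¹ at 12 h. These stand close to Wednesday's reading despite different charges, so we take both orders as near one.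

Monday's run holds the same free catalyst, 0.0240 M, and less reagent than starting material, so reagent is the limiting reagent and target cannot pass 54.2% of the starting material. Multiplying the clock by Monday's charged difference leaves 0.229% of its reagent at 12 h, so nearly all has gone and we reckon 54.0%. The same-point comparison falls just after Saturday's 1.4 h reading, past the first fast stretch, and we would claim no lead there.

The forecast gives orders of 1 in reagent (0.85 to 1.15) and 1 in starting material (0.85 to 1.15), and 54% for Monday's run (52.5% to 54.2%). It parts from us on the comparison, answering faster: “This is borderline, but faster”.

The flask gives 1.1 in reagent, 1.1 in starting material, alike for the comparison, and 54.0% for Monday's run.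

    2 free catalyst ⇌ catalyst dimer, settled at all times (30.00 L mol⁻¹)
    catalyst dimer + starting material + reagent → target + catalyst dimer (213.5 L² mol⁻² h⁻¹)
    starting material + reagent → target (0.3852 L mol⁻¹ h⁻¹)
    2 free catalyst → 2 spent catalyst (313.2 L mol⁻¹ h⁻¹)

The step from free catalyst to spent catalyst makes no difference to Monday's figure. Saturday's run reaches half of its starting material at a clock reading of 6.87 L mol⁻¹, which Wednesday's clock and late pace place at 17.5 h, and the flask stands there at 17.2 h.

The earlier runs and the new flask come from a simulation with made-up constants; the scatter is artificial.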